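**Retrosynthetic overview**

1. The C8=C9 alkene is cut last (E-selective Wittig): a C9–C18 allylic tributylphosphonium salt carrying the furan and C15, and a C2–C8 aldehyde carrying the O-methylated tetronate, C5 and C7. O-Demethylation then frees the tetronic acid.
2. The strategy rests on the C10–C16 segment: a straight seven-carbon run with methyl branches at C11 (on the C10=C11 alkene) and at C15. C15 lies eight bonds from the nearest stereocentre (C7), so it is set by a chiral zirconocene on a terminal C15=C16 alkene, which is extended in the same pot by the C17=C18 vinyl group.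
3. The achiral diene for that step comes from hept-1-en-6-yne by alkyne methylalumination (C11 methyl, E-alkene) and formaldehyde (C9). The furan is bought and joined at C18 by hydroboration and Suzuki coupling.
4. West half: C7 comes from (S)-3-bromo-2-methylpropan-1-ol, C5 from cinchonidine-modified platinum hydrogenation of an α-keto ester, and C2, C3 and the 3-methyl group from a propionate.
5. Ring order: the butenolide (tetronate) ring is the only ring made, by Dieckmann closure of C3–C4 in step 13. The furan ring is carried intact from 3-bromofuran.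

Key step: step 4

Remark on the chemistry: numbering is lactone carbonyl C2, ring carbons C3–C5, chain C6–C18 out to the furan. The SMILES is read as 5R,7R,15R with 8E,10E. The C15 purity after step 4 is set by the catalyst alone and cannot be raised later, so it is to be checked at compound 12 before material is carried on.

**East half (C9–C18 and furan)**

Step 1
Reactants: 1 5-bromopent-1-ene; 2 lithium acetylide–ethylenediamine complex
Product: 3 hept-1-en-6-yne
Conditions: DMSO, 10 °C → rt; distil
Reagents that add atoms: lithium acetylide–ethylenediamine complex (2), [Li+].[C-]#C.NCCN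
Why: SN2 alkylation of an acetylide by a primary bromide in DMSO should give the terminal alkyne, with the terminal alkene inert.

Step 2
Reactants: 3 hept-1-en-6-yne; 4 trimethylaluminium
Product: 7 (E)-3-methylocta-2,7-dien-1-ol, via alkenyldimethylalane 5 (not isolated), via lithium alanate 6 (not isolated)
Conditions: Me3Al, Cp2ZrCl2 (0.25 equiv), CH2Cl2, 0 °C → rt; evaporate; n-BuLi, hexane, 0 °C; (CH2O)n, THF, rt; aq. HCl
Reagents that add atoms: trimethylaluminium (4), C[Al](C)C; paraformaldehyde (as formaldehyde), C=O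
Why: Negishi zirconium-catalysed methylalumination should add CH3 and Al syn across the terminal alkyne (methyl to C11) much faster than Cp2ZrCl2/Me3Al touches the unactivated terminal alkene, and the alanate should add to formaldehyde with retention to give the E-allylic alcohol (C9).

Step 3
Reactants: 7 (E)-3-methylocta-2,7-dien-1-ol
Product: 8 tert-butyldimethyl{[(E)-3-methylocta-2,7-dien-1-yl]oxy}silane
Conditions: TBSCl, imidazole, DMF, 0 °C → rt
Reagents that add atoms: tert-butyldimethylsilyl chloride, CC(C)(C)[Si](C)(C)Cl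
Why: Standard silylation of a primary allylic alcohol should remove the acidic OH before the organoaluminium step.

Step 4
Reactants: 8 tert-butyldimethyl{[(E)-3-methylocta-2,7-dien-1-yl]oxy}silane; 4 trimethylaluminium; 9 vinyl bromide
Product: 12 tert-butyl{[(R,E)-3,7-dimethyldeca-2,9-dien-1-yl]oxy}dimethylsilane, via isoalkyldimethylalane 10 (not isolated), via alkylzinc triflate 11 (not isolated)
Conditions: Me3Al, (−)-bis(1-neomenthylindenyl)zirconium dichloride [(NMI)2ZrCl2, 5 mol %], methylaluminoxane (MeAlO)n, CH2Cl2, 0 °C → rt; evaporate volatiles; Zn(OTf)2, DMF, 70 °C; then vinyl bromide, PdCl2(DPEphos) (3 mol %), i-Bu2AlH (6 mol %), DMF, rt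
Reagents that add atoms: trimethylaluminium (4), C[Al](C)C; vinyl bromide (9), C=CBr
Why: This is the known zirconium-catalysed asymmetric carboalumination of a 1-alkene followed in the same pot by zinc transmetalation and Negishi-type vinylation: the cationic chiral methylzirconocene formed from (NMI)2ZrCl2, Me3Al and (MeAlO)n inserts the monosubstituted C15=C16 alkene with methyl to C15 and metal to C16, and Zr/Al exchange releases alane 10 and turns the catalyst over. Zn(OTf)2 in DMF should move the primary alkyl group to zinc (11), which transmetalates to the vinylpalladium bromide formed by oxidative addition of 9 to zerovalent palladium (made from PdCl2(DPEphos) by i-Bu2AlH), and reductive elimination forms C16–C17. No ring is closed. C15 is set by the catalyst alone: the (−)-neomenthylindenyl ligands select the alkene face that gives the (R)-2-methylalkyl metal, as with simple 1-alkenes, and the coupling cannot disturb it because C15 is not the metal-bearing carbon. The step needs site selectivity for the terminal alkene over the trisubstituted C10=C11 alkene, which the inertness of trisubstituted alkenes toward the zirconocene should secure, and it needs the distant allylic silyl ether to survive the Lewis acids. Face selectivity for methyl transfer is moderate by nature, so the enantiomeric purity of 12 is to be measured before it is used.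

Step 5
Reactants: 12 tert-butyl{[(R,E)-3,7-dimethyldeca-2,9-dien-1-yl]oxy}dimethylsilane; 13 3-bromofuran
Product: 15 tert-butyl{[(R,E)-10-(furan-3-yl)-3,7-dimethyldec-2-en-1-yl]oxy}dimethylsilane, via B-alkyl-9-BBN 14 (not isolated)
Conditions: 9-BBN, THF, 0 °C → rt; then 3-bromofuran, PdCl2(dppf) (5 mol %), aq. K3PO4, DMF, 50 °C
Reagents that add atoms: 3-bromofuran (13), Brc1ccoc1
Why: 9-BBN should hydroborate only the monosubstituted C17=C18 alkene with boron at C18, and the B-alkyl Suzuki–Miyaura coupling with the heteroaryl bromide should form the C18–furan bond without touching C15.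

Step 6
Reactants: 15 tert-butyl{[(R,E)-10-(furan-3-yl)-3,7-dimethyldec-2-en-1-yl]oxy}dimethylsilane
Product: 16 (R,E)-10-(furan-3-yl)-3,7-dimethyldec-2-en-1-ol
Conditions: Bu4NF, THF, 0 °C → rt
Reagents that add atoms: none
Why: Fluoride cleavage of the primary TBS ether should leave furan and alkene intact.

Step 7
Reactants: 16 (R,E)-10-(furan-3-yl)-3,7-dimethyldec-2-en-1-ol
Product: 17 3-[(R,E)-10-bromo-4,8-dimethyldec-8-en-1-yl]furan
Conditions: CBr4, PPh3, CH2Cl2, −20 → 0 °C; used at once
Reagents that add atoms: carbon tetrabromide, BrC(Br)(Br)Br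
Why: The Appel reaction should convert the primary allylic alcohol to the bromide under near-neutral conditions that the furan tolerates, without allylic transposition at low temperature.

Step 8
Reactants: 17 3-[(R,E)-10-bromo-4,8-dimethyldec-8-en-1-yl]furan
Product: 18 tributyl[(R,E)-10-(furan-3-yl)-3,7-dimethyldec-2-en-1-yl]phosphonium bromide
Conditions: PBu3, MeCN, rt
Reagents that add atoms: tributylphosphine, CCCCP(CCCC)CCCC
Why: SN2 quaternisation of tributylphosphine at the primary allylic carbon should give the salt with the C10=C11 geometry kept.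

**West half (C2–C8 methyl tetronate aldehyde)**

Step 9
Reactants: 19 (S)-3-bromo-2-methylpropan-1-ol
Product: 20 (S)-(3-bromo-2-methylpropoxy)triisopropylsilane
Conditions: TIPSCl, imidazole, DMF, 0 °C → rt
Reagents that add atoms: triisopropylsilyl chloride, CC(C)[Si](Cl)(C(C)C)C(C)C
Why: Silylation gives an ether that should survive Grignard formation, hydrogenation in acetic acid and LiN(SiMe3)2, and that has no arene to be reduced on platinum.

Step 10
Reactants: 20 (S)-(3-bromo-2-methylpropoxy)triisopropylsilane; 21 diethyl oxalate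
Product: 23 ethyl (R)-4-methyl-2-oxo-5-[(triisopropylsilyl)oxy]pentanoate, via Grignard reagent 22 (not isolated)
Conditions: Mg, THF, 40 °C; added to diethyl oxalate (3 equiv), THF, −78 °C; 1 M HCl
Reagents that add atoms: diethyl oxalate (21), CCOC(=O)C(=O)OCC
Why: Grignard acylation with excess oxalate at −78 °C should stop at the α-keto ester because the tetrahedral adduct is stable in the cold, and C7 is not enolisable in the product.

Step 11
Reactants: 23 ethyl (R)-4-methyl-2-oxo-5-[(triisopropylsilyl)oxy]pentanoate
Product: 24 ethyl (2R,4R)-2-hydroxy-4-methyl-5-[(triisopropylsilyl)oxy]pentanoate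
Conditions: H2 (60 bar), 5% Pt/Al2O3, cinchonidine, toluene/AcOH, rt
Reagents that add atoms: none
Why: Cinchona-modified platinum hydrogenation of α-keto esters (Orito reaction) with cinchonidine delivers the (R)-α-hydroxy ester, so C5 is set by the alkaloid modifier, and the C5 epimer is a diastereomer that should be removable by chromatography.

Step 12
Reactants: 24 ethyl (2R,4R)-2-hydroxy-4-methyl-5-[(triisopropylsilyl)oxy]pentanoate
Product: 25 ethyl (2R,4R)-4-methyl-2-(propanoyloxy)-5-[(triisopropylsilyl)oxy]pentanoate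
Conditions: (EtCO)2O, Et3N, DMAP (cat.), CH2Cl2, 0 °C → rt
Reagents that add atoms: propionic anhydride, CCC(=O)OC(=O)CC
Why: DMAP-catalysed acylation of the secondary alcohol should proceed without affecting C5.

Step 13
Reactants: 25 ethyl (2R,4R)-4-methyl-2-(propanoyloxy)-5-[(triisopropylsilyl)oxy]pentanoate
Product: 26 (R)-4-hydroxy-3-methyl-5-{(R)-2-methyl-3-[(triisopropylsilyl)oxy]propyl}furan-2(5H)-one
Conditions: LiN(SiMe3)2 (2.2 equiv), THF, −78 → 0 °C; 1 M HCl
Reagents that add atoms: none
Why: Dieckmann (intramolecular Claisen) cyclisation of the propionate enolate onto the ethyl ester should close the five-membered lactone by forming C3–C4 (5-exo-trig), and the tetronate anion formed resists further deprotonation, so C5 should be retained.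

Step 14
Reactants: 26 (R)-4-hydroxy-3-methyl-5-{(R)-2-methyl-3-[(triisopropylsilyl)oxy]propyl}furan-2(5H)-one
Product: 27 (R)-4-methoxy-3-methyl-5-{(R)-2-methyl-3-[(triisopropylsilyl)oxy]propyl}furan-2(5H)-one
Conditions: Me2SO4, K2CO3, acetone, rt
Reagents that add atoms: dimethyl sulfate, COS(=O)(=O)OC
Why: O-Alkylation of the vinylogous acid with a hard methylating agent should give the 4-methoxy butenolide, which masks the acidic OH for the Wittig step.

Step 15
Reactants: 27 (R)-4-methoxy-3-methyl-5-{(R)-2-methyl-3-[(triisopropylsilyl)oxy]propyl}furan-2(5H)-one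
Product: 28 (R)-5-[(R)-3-hydroxy-2-methylpropyl]-4-methoxy-3-methylfuran-2(5H)-one
Conditions: HF·pyridine, pyridine, THF, 0 °C → rt
Reagents that add atoms: none
Why: Buffered HF should cleave the primary silyl ether without exposing the C5–H of the methyl tetronate to base.

Step 16
Reactants: 28 (R)-5-[(R)-3-hydroxy-2-methylpropyl]-4-methoxy-3-methylfuran-2(5H)-one
Product: 29 (R)-3-[(R)-3-methoxy-4-methyl-5-oxo-2,5-dihydrofuran-2-yl]-2-methylpropanal
Conditions: Dess–Martin periodinane, CH2Cl2, 0 °C → rt; used at once
Reagents that add atoms: none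
Why: Dess–Martin oxidation under non-basic conditions should give the α-methyl aldehyde without epimerising C7.

**Union and end game**

Step 17
Reactants: 18 tributyl[(R,E)-10-(furan-3-yl)-3,7-dimethyldec-2-en-1-yl]phosphonium bromide; 29 (R)-3-[(R)-3-methoxy-4-methyl-5-oxo-2,5-dihydrofuran-2-yl]-2-methylpropanal
Product: 31 (R)-5-[(2R,3E,5E,10R)-13-(furan-3-yl)-2,6,10-trimethyltrideca-3,5-dien-1-yl]-4-methoxy-3-methylfuran-2(5H)-one, via phosphonium ylide 30 (not isolated)
Conditions: KOtBu (0.95 equiv to salt), THF, −78 °C; then aldehyde 29, −78 → 0 °C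
Reagents that add atoms: none
Why: In this Wittig olefination, ylides from allylic tributylphosphonium salts are known to favour the E-alkene through the trans-oxaphosphetane, so C8=C9 should form E with the C10=C11 geometry kept, and the sub-stoichiometric base and low temperature should protect the C7 and C5 hydrogens.

Step 18
Reactants: 31 (R)-5-[(2R,3E,5E,10R)-13-(furan-3-yl)-2,6,10-trimethyltrideca-3,5-dien-1-yl]-4-methoxy-3-methylfuran-2(5H)-one
Product: 32 (R)-5-[(2R,3E,5E,10R)-13-(furan-3-yl)-2,6,10-trimethyltrideca-3,5-dien-1-yl]-4-hydroxy-3-methylfuran-2(5H)-one (CNP0246504.1)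
Conditions: LiCl, DMF, 100 °C; then 1 M HCl
Reagents that add atoms: none
Why: SN2 attack of chloride on the O-methyl group of the vinylogous carbonate should release the tetronate anion, a good leaving group, without touching any stereocentre or the diene.

**Compound list**

1 | 5-bromopent-1-ene | C=CCCCBr | starting material
2 | lithium acetylide–ethylenediamine complex | [Li+].[C-]#C.NCCN | starting material
3 | hept-1-en-6-yne | C=CCCCC#C | intermediate
4 | trimethylaluminium | C[Al](C)C | starting material
5 | (E)-dimethyl(2-methylhepta-1,6-dien-1-yl)alane | C=CCCC/C(C)=C/[Al](C)C | intermediate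
6 | lithium butyldimethyl[(E)-2-methylhepta-1,6-dien-1-yl]aluminate | [Li+].CCCC[Al-](C)(C)/C=C(\C)CCCC=C | intermediate
7 | (E)-3-methylocta-2,7-dien-1-ol | C=CCCC/C(C)=C/CO | intermediate
8 | tert-butyldimethyl{[(E)-3-methylocta-2,7-dien-1-yl]oxy}silane | C=CCCC/C(C)=C/CO[Si](C)(C)C(C)(C)C | intermediate
9 | vinyl bromide | C=CBr | starting material
10 | {(R,E)-8-[(tert-butyldimethylsilyl)oxy]-2,6-dimethyloct-6-en-1-yl}dimethylalane | C[Al](C)C[C@H](C)CCC/C(C)=C/CO[Si](C)(C)C(C)(C)C | intermediate
11 | {(R,E)-8-[(tert-butyldimethylsilyl)oxy]-2,6-dimethyloct-6-en-1-yl}zinc trifluoromethanesulfonate | FC(F)(F)S(=O)(=O)O[Zn]C[C@H](C)CCC/C(C)=C/CO[Si](C)(C)C(C)(C)C | intermediate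
12 | tert-butyl{[(R,E)-3,7-dimethyldeca-2,9-dien-1-yl]oxy}dimethylsilane | C=CC[C@H](C)CCC/C(C)=C/CO[Si](C)(C)C(C)(C)C | intermediate
13 | 3-bromofuran | Brc1ccoc1 | starting material
14 | 9-{(E)-10-[(tert-butyldimethylsilyl)oxy]-4,8-dimethyldec-8-en-1-yl}-9-borabicyclo[3.3.1]nonane, C15 configuration as in 12 (formal descriptor S because boron ranks below carbon) | CC(C)(C)[Si](C)(C)OC/C=C(\C)CCC[C@@H](C)CCCB1C2CCCC1CCC2 | intermediate
15 | tert-butyl{[(R,E)-10-(furan-3-yl)-3,7-dimethyldec-2-en-1-yl]oxy}dimethylsilane | CC(C)(C)[Si](C)(C)OC/C=C(\C)CCC[C@@H](C)CCCc1ccoc1 | intermediate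
16 | (R,E)-10-(furan-3-yl)-3,7-dimethyldec-2-en-1-ol | OC/C=C(\C)CCC[C@@H](C)CCCc1ccoc1 | intermediate
17 | 3-[(R,E)-10-bromo-4,8-dimethyldec-8-en-1-yl]furan | BrC/C=C(\C)CCC[C@@H](C)CCCc1ccoc1 | intermediate
18 | tributyl[(R,E)-10-(furan-3-yl)-3,7-dimethyldec-2-en-1-yl]phosphonium bromide | CCCC[P+](CCCC)(CCCC)C/C=C(\C)CCC[C@@H](C)CCCc1ccoc1.[Br-] | intermediate
19 | (S)-3-bromo-2-methylpropan-1-ol | BrC[C@@H](C)CO | starting material
20 | (S)-(3-bromo-2-methylpropoxy)triisopropylsilane | BrC[C@@H](C)CO[Si](C(C)C)(C(C)C)C(C)C | intermediate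
21 | diethyl oxalate | CCOC(=O)C(=O)OCC | starting material
22 | {(S)-2-methyl-3-[(triisopropylsilyl)oxy]propyl}magnesium bromide | Br[Mg]C[C@@H](C)CO[Si](C(C)C)(C(C)C)C(C)C | intermediate
23 | ethyl (R)-4-methyl-2-oxo-5-[(triisopropylsilyl)oxy]pentanoate | CCOC(=O)C(=O)C[C@@H](C)CO[Si](C(C)C)(C(C)C)C(C)C | intermediate
24 | ethyl (2R,4R)-2-hydroxy-4-methyl-5-[(triisopropylsilyl)oxy]pentanoate | CCOC(=O)[C@H](O)C[C@@H](C)CO[Si](C(C)C)(C(C)C)C(C)C | intermediate
25 | ethyl (2R,4R)-4-methyl-2-(propanoyloxy)-5-[(triisopropylsilyl)oxy]pentanoate | CCOC(=O)[C@H](OC(=O)CC)C[C@@H](C)CO[Si](C(C)C)(C(C)C)C(C)C | intermediate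
26 | (R)-4-hydroxy-3-methyl-5-{(R)-2-methyl-3-[(triisopropylsilyl)oxy]propyl}furan-2(5H)-one | CC1=C(O)[C@@H](C[C@@H](C)CO[Si](C(C)C)(C(C)C)C(C)C)OC1=O | intermediate
27 | (R)-4-methoxy-3-methyl-5-{(R)-2-methyl-3-[(triisopropylsilyl)oxy]propyl}furan-2(5H)-one | CC1=C(OC)[C@@H](C[C@@H](C)CO[Si](C(C)C)(C(C)C)C(C)C)OC1=O | intermediate
28 | (R)-5-[(R)-3-hydroxy-2-methylpropyl]-4-methoxy-3-methylfuran-2(5H)-one | CC1=C(OC)[C@@H](C[C@@H](C)CO)OC1=O | intermediate
29 | (R)-3-[(R)-3-methoxy-4-methyl-5-oxo-2,5-dihydrofuran-2-yl]-2-methylpropanal | CC1=C(OC)[C@@H](C[C@@H](C)C=O)OC1=O | intermediate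
30 | tributyl[(R,E)-10-(furan-3-yl)-3,7-dimethyldec-2-en-1-ylidene]phosphorane (ylide) | CCCC[P+](CCCC)(CCCC)[CH-]/C=C(\C)CCC[C@@H](C)CCCc1ccoc1 | intermediate
31 | (R)-5-[(2R,3E,5E,10R)-13-(furan-3-yl)-2,6,10-trimethyltrideca-3,5-dien-1-yl]-4-methoxy-3-methylfuran-2(5H)-one | CC1=C(OC)[C@@H](C[C@@H](C)/C=C/C=C(\C)CCC[C@@H](C)CCCc2ccoc2)OC1=O | intermediate
32 | (R)-5-[(2R,3E,5E,10R)-13-(furan-3-yl)-2,6,10-trimethyltrideca-3,5-dien-1-yl]-4-hydroxy-3-methylfuran-2(5H)-one (CNP0246504.1) | CC1=C(O)[C@@H](C[C@@H](C)/C=C/C=C(\C)CCC[C@@H](C)CCCc2ccoc2)OC1=O | target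

**Step count and risks**

Total step count: 18. Longest linear sequence: 10 steps (steps 1–8, 17, 18; the west branch, steps 9–16, 17, 18, is equally long).

The three steps most likely to fail:

Step 4. Face selection in the methyl transfer to C15 may be incomplete, and the alane may be partly lost in the zinc and palladium stage. A C15-epimeric series would then run through to 32, where it cannot be separated. The fallback sets out from 8 and comes back at 12. Alane 10 is made as in step 4 but is oxidised with dry O2 to the alcohol (R,E)-8-[(tert-butyldimethylsilyl)oxy]-2,6-dimethyloct-6-en-1-ol F1. F1 is stirred with a Burkholderia cepacia lipase (Amano PS) and vinyl acetate, which is expected to acetylate the minor enantiomer faster and remove it as (S,E)-8-[(tert-butyldimethylsilyl)oxy]-2,6-dimethyloct-6-en-1-yl acetate F2, so that the recovered F1 should be enantiomerically enriched. F1 is converted with I2, PPh3 and imidazole into tert-butyl{[(R,E)-8-iodo-3,7-dimethyloct-2-en-1-yl]oxy}dimethylsilane F3. Zinc dust with LiCl in THF should insert to give {(R,E)-8-[(tert-butyldimethylsilyl)oxy]-2,6-dimethyloct-6-en-1-yl}zinc iodide F4, and Negishi coupling with vinyl bromide 9 under Pd(PPh3)4 gives 12.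

Step 11. Face selection on the modified platinum surface may be poor for this β-branched, silyloxy-bearing keto ester, giving low diastereoselectivity at C5. The fallback sets out from 23 and comes back at 25. Reduction of 23 with NaBH4 in MeOH at −20 °C gives 24 together with its C5 epimer, ethyl (2S,4R)-2-hydroxy-4-methyl-5-[(triisopropylsilyl)oxy]pentanoate F5, and the two diastereomers are separated by chromatography. 24 goes on through step 12. F5 is esterified with propionic acid under Mitsunobu conditions (PPh3, DIAD, THF, 0 °C), which inverts C5 and gives 25 directly, so both streams converge.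

Step 17. The ylide may act as a base toward the C5–H of the methyl tetronate or the C7–H next to the aldehyde, which would consume ylide and epimerise C5 or C7, and E-selectivity at C8=C9 may be incomplete. The fallback sets out from 25 and 18 and comes back at 32. It moves the olefination ahead of tetronate formation, so that the acidic butenolide is absent and no O-methyl group has to be removed. 25 is desilylated with HF·pyridine to ethyl (2R,4R)-5-hydroxy-4-methyl-2-(propanoyloxy)pentanoate F6. This is oxidised without storage (δ-lactonisation is possible) with Dess–Martin periodinane to ethyl (2R,4R)-4-methyl-5-oxo-2-(propanoyloxy)pentanoate F7. Wittig reaction of F7 with ylide 30 from 18, as in step 17, gives ethyl (2R,4R,5E,7E,12R)-15-(furan-3-yl)-4,8,12-trimethyl-2-(propanoyloxy)pentadeca-5,7-dienoate F8. Dieckmann cyclisation of F8 with LiN(SiMe3)2 in THF at −78 → 0 °C and acid work-up closes the lactone last and gives 32.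

**Further compounds**

F1 | step 4 | (R,E)-8-[(tert-butyldimethylsilyl)oxy]-2,6-dimethyloct-6-en-1-ol | OC[C@H](C)CCC/C(C)=C/CO[Si](C)(C)C(C)(C)C
F2 | step 4 | (S,E)-8-[(tert-butyldimethylsilyl)oxy]-2,6-dimethyloct-6-en-1-yl acetate | CC(=O)OC[C@@H](C)CCC/C(C)=C/CO[Si](C)(C)C(C)(C)C
F3 | step 4 | tert-butyl{[(R,E)-8-iodo-3,7-dimethyloct-2-en-1-yl]oxy}dimethylsilane | IC[C@H](C)CCC/C(C)=C/CO[Si](C)(C)C(C)(C)C
F4 | step 4 | {(R,E)-8-[(tert-butyldimethylsilyl)oxy]-2,6-dimethyloct-6-en-1-yl}zinc iodide | I[Zn]C[C@H](C)CCC/C(C)=C/CO[Si](C)(C)C(C)(C)C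
F5 | step 11 | ethyl (2S,4R)-2-hydroxy-4-methyl-5-[(triisopropylsilyl)oxy]pentanoate | CCOC(=O)[C@@H](O)C[C@@H](C)CO[Si](C(C)C)(C(C)C)C(C)C
F6 | step 17 | ethyl (2R,4R)-5-hydroxy-4-methyl-2-(propanoyloxy)pentanoate | CCOC(=O)[C@H](OC(=O)CC)C[C@@H](C)CO
F7 | step 17 | ethyl (2R,4R)-4-methyl-5-oxo-2-(propanoyloxy)pentanoate | CCOC(=O)[C@H](OC(=O)CC)C[C@@H](C)C=O
F8 | step 17 | ethyl (2R,4R,5E,7E,12R)-15-(furan-3-yl)-4,8,12-trimethyl-2-(propanoyloxy)pentadeca-5,7-dienoate | CCOC(=O)[C@H](OC(=O)CC)C[C@@H](C)/C=C/C=C(\C)CCC[C@@H](C)CCCc1ccoc1
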